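**Retrosynthetic overview**

Ring numbering: C1 (CH–O-acyl), C2 (C=O), C3 (C(CH3)OH), C4 (CHOH), C5 (CH2), C6 (CH carrying the side chain C7(=CH2)–C8(=O)–C9=C10–C11(CH3)2OOH).
Enabling feature: the C1 isovalerate is read as the Baeyer–Villiger retron of a C1 isovaleryl ketone. The trans C1/C6 pair then becomes an (E)-enone, C2–C3(CH3)–C4–C5 a 1-silyloxy-2-methylbutadiene, and the cyclohexane ring (the only ring of the target) a [4+2] adduct; the C1–acyl bond, absent from the target, steers the cycloaddition and is later cut by oxygen insertion.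
Disconnections, backwards: C11–OOH and C9=C10 by singlet-oxygen ene reaction; C4–OH by trans-diaxial hydrolysis of a C3–C4 epoxy ketone; C7–C8 by Nozaki–Hiyama–Kishi coupling of a C7 alkenyl bromide; C1–O by Baeyer–Villiger oxidation; the C3–C4 epoxide directed by a temporary C2 silyloxy stereocentre; C1–C2 and C5–C6 by Diels–Alder reaction.
Ring order: cyclohexene (step 5), then a temporary oxirane (step 6, opened in step 12).

Key step: step 5

Remark: locants in the text follow the target numbering above; the systematic names of the bicyclic intermediates carry their own locants.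
Remark (assumption): the (R)-oxazaborolidinium catalyst is chosen on the assumption that, with enone 10, it delivers the diene to the face of the acyl-bearing alkene carbon on which acyl group, β-carbon and hydrogen run clockwise, which is the face needed here; the (S)-catalyst would be used if the sense proved opposite.

**Route**

Step 1
Reactants: 1 (2E)-2-methylbut-2-enal
Product: 2 tert-butyl(dimethyl){[(1E)-2-methylbuta-1,3-dien-1-yl]oxy}silane
Conditions: TBSOTf, Et3N, Et2O, 0 °C to rt
Reagents that add atoms: tert-butyldimethylsilyl trifluoromethanesulfonate, CC(C)(C)[Si](C)(C)OS(=O)(=O)C(F)(F)F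
Why: Silyl dienol ether formation by soft enolisation: O-silylation gives a silyloxocarbenium ion from which Et3N removes a γ-proton, and the (1E)-diene should predominate, the (1Z)-isomer being unable to reach the s-cis geometry needed in step 5.

Step 2
Reactants: 3 prop-2-enal
Product: 5 2-bromoprop-2-enal, via 2,3-dibromopropanal 4 (not isolated)
Conditions: Br2, CH2Cl2, 0 °C; then Et3N, 0 °C
Reagents that add atoms: bromine, BrBr
Why: Bromine addition to the alkene followed by base-induced (E1cB) loss of HBr from the α-bromo aldehyde is the standard bromination–dehydrobromination route to α-bromo enals.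

Step 3
Reactants: 6 methyl(triphenyl)phosphonium bromide (2 equiv); 7 3-methylbutanoyl chloride
Product: 9 4-methyl-1-(triphenyl-λ5-phosphanylidene)pentan-2-one, via methylidene(triphenyl)-λ5-phosphane 8 (not isolated)
Conditions: n-BuLi (2 equiv), THF, 0 °C; then 7, −78 °C to rt
Reagents that add atoms: none
Why: C-Acylation of a phosphorus ylide: the ylide attacks the acid chloride and the second equivalent of ylide deprotonates the β-keto phosphonium salt (transylidation) to give the stabilised acyl ylide.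

Step 4
Reactants: 5 2-bromoprop-2-enal; 9 4-methyl-1-(triphenyl-λ5-phosphanylidene)pentan-2-one
Product: 10 (3E)-2-bromo-7-methylocta-1,3-dien-5-one
Conditions: CH2Cl2, 0 °C to rt
Reagents that add atoms: none
Why: Wittig olefination with a stabilised acyl ylide should give the (E)-enone, and the neutral conditions spare the base-sensitive bromo enal.

Step 5
Reactants: 2 tert-butyl(dimethyl){[(1E)-2-methylbuta-1,3-dien-1-yl]oxy}silane (1.5 equiv); 10 (3E)-2-bromo-7-methylocta-1,3-dien-5-one
Product: 11 1-[(1S,2S,6R)-6-(1-bromoethenyl)-2-{[tert-butyl(dimethyl)silyl]oxy}-3-methylcyclohex-3-en-1-yl]-3-methylbutan-1-one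
Conditions: (R)-oxazaborolidinium triflimide (20 mol %; from (R)-α,α-diphenylprolinol, tri(o-tolyl)boroxine and Tf2NH), CH2Cl2, −78 to −40 °C
Reagents that add atoms: none
Why: The boron Lewis acid binds the single carbonyl group of 10 and a concerted, asynchronous, normal-electron-demand Diels–Alder reaction follows, in which the CH2 terminus of the diene (C5) bonds to the enone β-carbon (C6) ahead of the bond between the silyloxy-bearing terminus (C2) and the α-carbon (C1); the closest precedent is the chiral oxazaborolidinium-catalysed cycloaddition of acyclic β-substituted enones with silyloxy dienes. The cyclohexene ring is closed by suprafacial [4+2] cycloaddition, so only orbital symmetry governs the closure. The trans relation of C1 and C6 is carried over from the (E)-alkene of 10, the C2 silyloxy group is placed cis to the C1 acyl group by the endo transition state of the (1E)-diene, and the absolute configuration comes from the catalyst, which shields one face of the bound enone. Regioselectivity is secured by the match of the largest HOMO coefficient of the 1-silyloxydiene (CH2 terminus) with the largest LUMO coefficient of the bound enone (β-carbon). Site selectivity for the α,β-alkene over the 1-bromovinyl group is expected because only the former is attached to the activated carbonyl and because reaction at the bromoalkene would have to create a quaternary C–Br centre next to the substituted diene terminus.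

Step 6
Reactants: 11 1-[(1S,2S,6R)-6-(1-bromoethenyl)-2-{[tert-butyl(dimethyl)silyl]oxy}-3-methylcyclohex-3-en-1-yl]-3-methylbutan-1-one
Product: 12 1-[(1S,2S,3S,4R,6S)-4-(1-bromoethenyl)-2-{[tert-butyl(dimethyl)silyl]oxy}-1-methyl-7-oxabicyclo[4.1.0]heptan-3-yl]-3-methylbutan-1-one
Conditions: mCPBA (1.1 equiv), NaHCO3 (buffer), CH2Cl2, 0 °C
Reagents that add atoms: 3-chloroperbenzoic acid, OOC(=O)c1cccc(Cl)c1
Why: Prilezhaev epoxidation of the only electron-rich alkene (C3=C4; the bromoalkene is deactivated and the ketone reacts far more slowly), with the peracid approaching anti to the pseudo-axial allylic C2 silyloxy group, which sets C3 and C4 with the epoxide oxygen cis to the C6 substituent.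

Step 7
Reactants: 12 1-[(1S,2S,3S,4R,6S)-4-(1-bromoethenyl)-2-{[tert-butyl(dimethyl)silyl]oxy}-1-methyl-7-oxabicyclo[4.1.0]heptan-3-yl]-3-methylbutan-1-one
Product: 13 (1S,2S,3S,4R,6S)-4-(1-bromoethenyl)-2-{[tert-butyl(dimethyl)silyl]oxy}-1-methyl-7-oxabicyclo[4.1.0]heptan-3-yl 3-methylbutanoate
Conditions: CF3CO3H (pre-formed solution), Na2HPO4 (buffer), CH2Cl2, 0 °C to rt
Reagents that add atoms: trifluoroperacetic acid, OOC(=O)C(F)(F)F
Why: Baeyer–Villiger oxidation: in the Criegee adduct the secondary ring carbon C1 should migrate in preference to the primary isobutyl CH2, with retention at C1, so the isovaleryl ketone becomes the isovalerate of the target, while the deactivated bromoalkene and the buffered epoxide are expected to survive.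

Step 8
Reactants: 14 4-methylpent-3-en-1-ol
Product: 15 4-methylpent-3-enal
Conditions: DMP (1,1,1-triacetoxy-1,1-dihydro-1,2-benziodoxol-3(1H)-one), NaHCO3 (buffer), CH2Cl2, 0 °C; used at once
Reagents that add atoms: none
Why: Periodinane oxidation of a primary alcohol under buffered, non-enolising conditions should give the β,γ-unsaturated aldehyde without moving the double bond into conjugation.

Step 9
Reactants: 13 (1S,2S,3S,4R,6S)-4-(1-bromoethenyl)-2-{[tert-butyl(dimethyl)silyl]oxy}-1-methyl-7-oxabicyclo[4.1.0]heptan-3-yl 3-methylbutanoate; 15 4-methylpent-3-enal (2 equiv)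
Product: 16 (1S,2S,3S,4S,6S)-2-{[tert-butyl(dimethyl)silyl]oxy}-4-(3-hydroxy-6-methylhepta-1,5-dien-2-yl)-1-methyl-7-oxabicyclo[4.1.0]heptan-3-yl 3-methylbutanoate (both C8 epimers)
Conditions: CrCl2 (6 equiv), NiCl2 (5 mol %), DMF, rt
Reagents that add atoms: none
Why: Nozaki–Hiyama–Kishi coupling: nickel-catalysed insertion into the alkenyl C–Br bond, transmetalation to chromium and 1,2-addition of the alkenylchromium species to the aldehyde form C7–C8 in the presence of ester, epoxide and silyl ether; the new C8 carbinol centre is formed as a mixture and is removed by oxidation in step 11.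

Step 10
Reactants: 16 (1S,2S,3S,4S,6S)-2-{[tert-butyl(dimethyl)silyl]oxy}-4-(3-hydroxy-6-methylhepta-1,5-dien-2-yl)-1-methyl-7-oxabicyclo[4.1.0]heptan-3-yl 3-methylbutanoate
Product: 17 (1R,2S,3S,4S,6S)-2-hydroxy-4-(3-hydroxy-6-methylhepta-1,5-dien-2-yl)-1-methyl-7-oxabicyclo[4.1.0]heptan-3-yl 3-methylbutanoate
Conditions: HF·pyridine, pyridine, THF, 0 °C to rt
Reagents that add atoms: none
Why: Fluoride-mediated cleavage of the secondary silyl ether under non-basic, pyridine-buffered conditions, which should avoid acyl migration from O1 to the neighbouring cis O2 and migration or opening of the epoxide.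

Step 11
Reactants: 17 (1R,2S,3S,4S,6S)-2-hydroxy-4-(3-hydroxy-6-methylhepta-1,5-dien-2-yl)-1-methyl-7-oxabicyclo[4.1.0]heptan-3-yl 3-methylbutanoate
Product: 18 (1S,3S,4S,6S)-1-methyl-4-(6-methyl-3-oxohepta-1,5-dien-2-yl)-2-oxo-7-oxabicyclo[4.1.0]heptan-3-yl 3-methylbutanoate
Conditions: DMP (3 equiv), NaHCO3 (buffer), CH2Cl2, 0 °C to rt
Reagents that add atoms: none
Why: Periodinane oxidation of both secondary alcohols should give the C2 ketone (erasing the temporary C2 stereocentre) and the C8 ketone under buffered conditions that leave the C10=C11 double bond out of conjugation.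

Step 12
Reactants: 18 (1S,3S,4S,6S)-1-methyl-4-(6-methyl-3-oxohepta-1,5-dien-2-yl)-2-oxo-7-oxabicyclo[4.1.0]heptan-3-yl 3-methylbutanoate
Product: 19 (1S,3S,4R,6S)-3,4-dihydroxy-3-methyl-6-(6-methyl-3-oxohepta-1,5-dien-2-yl)-2-oxocyclohexyl 3-methylbutanoate
Conditions: HClO4 (0.5 M aq., cat.), THF, 0 °C to rt
Reagents that add atoms: water, O
Why: Acid-catalysed hydrolysis of an α,β-epoxy ketone: water should attack C4, the epoxide carbon remote from the carbonyl, with inversion in a trans-diaxial opening that keeps the C1 and C6 substituents equatorial, while the C3–O bond is retained, which sets C4 (R) and leaves C3 (S).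

Step 13
Reactants: 19 (1S,3S,4R,6S)-3,4-dihydroxy-3-methyl-6-(6-methyl-3-oxohepta-1,5-dien-2-yl)-2-oxocyclohexyl 3-methylbutanoate
Product: 20 (1S,3S,4R,6S)-3,4-dihydroxy-6-[(4E)-6-hydroperoxy-6-methyl-3-oxohepta-1,4-dien-2-yl]-3-methyl-2-oxocyclohexyl 3-methylbutanoate
Conditions: O2, 5,10,15,20-tetraphenylporphyrin (cat.), visible light, CH2Cl2, −20 °C
Reagents that add atoms: dioxygen, O=O
Why: Schenck ene reaction of singlet oxygen with the electron-rich C10=C11 alkene (the C7 methylene enone is inert): abstraction of an activated C9 hydrogen next to the ketone should give the conjugated (E)-C9=C10 alkene and the tertiary C11 hydroperoxide, the known preference of β,γ-unsaturated carbonyl compounds.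

**Compound list**

1 | (2E)-2-methylbut-2-enal | C/C=C(\C)C=O | starting material
2 | tert-butyl(dimethyl){[(1E)-2-methylbuta-1,3-dien-1-yl]oxy}silane | C=C/C(C)=C/O[Si](C)(C)C(C)(C)C | intermediate
3 | prop-2-enal | C=CC=O | starting material
4 | 2,3-dibromopropanal | O=CC(Br)CBr | intermediate
5 | 2-bromoprop-2-enal | C=C(Br)C=O | intermediate
6 | methyl(triphenyl)phosphonium bromide | C[P+](c1ccccc1)(c1ccccc1)c1ccccc1.[Br-] | starting material
7 | 3-methylbutanoyl chloride | CC(C)CC(=O)Cl | starting material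
8 | methylidene(triphenyl)-λ5-phosphane | C=P(c1ccccc1)(c1ccccc1)c1ccccc1 | intermediate
9 | 4-methyl-1-(triphenyl-λ5-phosphanylidene)pentan-2-one | CC(C)CC(=O)C=P(c1ccccc1)(c1ccccc1)c1ccccc1 | intermediate
10 | (3E)-2-bromo-7-methylocta-1,3-dien-5-one | C=C(Br)/C=C/C(=O)CC(C)C | intermediate
11 | 1-[(1S,2S,6R)-6-(1-bromoethenyl)-2-{[tert-butyl(dimethyl)silyl]oxy}-3-methylcyclohex-3-en-1-yl]-3-methylbutan-1-one | C=C(Br)[C@@H]1CC=C(C)[C@@H](O[Si](C)(C)C(C)(C)C)[C@H]1C(=O)CC(C)C | intermediate
12 | 1-[(1S,2S,3S,4R,6S)-4-(1-bromoethenyl)-2-{[tert-butyl(dimethyl)silyl]oxy}-1-methyl-7-oxabicyclo[4.1.0]heptan-3-yl]-3-methylbutan-1-one | C=C(Br)[C@@H]1C[C@@H]2O[C@]2(C)[C@@H](O[Si](C)(C)C(C)(C)C)[C@H]1C(=O)CC(C)C | intermediate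
13 | (1S,2S,3S,4R,6S)-4-(1-bromoethenyl)-2-{[tert-butyl(dimethyl)silyl]oxy}-1-methyl-7-oxabicyclo[4.1.0]heptan-3-yl 3-methylbutanoate | C=C(Br)[C@@H]1C[C@@H]2O[C@]2(C)[C@@H](O[Si](C)(C)C(C)(C)C)[C@H]1OC(=O)CC(C)C | intermediate
14 | 4-methylpent-3-en-1-ol | CC(C)=CCCO | starting material
15 | 4-methylpent-3-enal | CC(C)=CCC=O | intermediate
16 | (1S,2S,3S,4S,6S)-2-{[tert-butyl(dimethyl)silyl]oxy}-4-(3-hydroxy-6-methylhepta-1,5-dien-2-yl)-1-methyl-7-oxabicyclo[4.1.0]heptan-3-yl 3-methylbutanoate (both carbinol epimers) | C=C(C(O)CC=C(C)C)[C@@H]1C[C@@H]2O[C@]2(C)[C@@H](O[Si](C)(C)C(C)(C)C)[C@H]1OC(=O)CC(C)C | intermediate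
17 | (1R,2S,3S,4S,6S)-2-hydroxy-4-(3-hydroxy-6-methylhepta-1,5-dien-2-yl)-1-methyl-7-oxabicyclo[4.1.0]heptan-3-yl 3-methylbutanoate (both carbinol epimers) | C=C(C(O)CC=C(C)C)[C@@H]1C[C@@H]2O[C@]2(C)[C@@H](O)[C@H]1OC(=O)CC(C)C | intermediate
18 | (1S,3S,4S,6S)-1-methyl-4-(6-methyl-3-oxohepta-1,5-dien-2-yl)-2-oxo-7-oxabicyclo[4.1.0]heptan-3-yl 3-methylbutanoate | C=C(C(=O)CC=C(C)C)[C@@H]1C[C@@H]2O[C@]2(C)C(=O)[C@H]1OC(=O)CC(C)C | intermediate
19 | (1S,3S,4R,6S)-3,4-dihydroxy-3-methyl-6-(6-methyl-3-oxohepta-1,5-dien-2-yl)-2-oxocyclohexyl 3-methylbutanoate | C=C(C(=O)CC=C(C)C)[C@@H]1C[C@@H](O)[C@](C)(O)C(=O)[C@H]1OC(=O)CC(C)C | intermediate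
20 | (1S,3S,4R,6S)-3,4-dihydroxy-6-[(4E)-6-hydroperoxy-6-methyl-3-oxohepta-1,4-dien-2-yl]-3-methyl-2-oxocyclohexyl 3-methylbutanoate | C=C(C(=O)/C=C/C(C)(C)OO)[C@@H]1C[C@@H](O)[C@](C)(O)C(=O)[C@H]1OC(=O)CC(C)C | target

**Step count and risks**

Total step count: 13. Longest linear sequence: 10 steps (3, 4, 5, 6, 7, 9, 10, 11, 12, 13).

Steps most likely to fail:

1. Step 5. The cycloaddition may occur across the 1-bromovinyl terminus, may stop at vinylogous conjugate addition without ring closure, or may suffer a catalyst-independent silyl-cation background reaction that erodes the enantioselectivity. Fallback: the 1-bromovinyl group is replaced by an ethynyl group, which offers no second dienophile site and is inert to peracids. The fallback sets out from 9, whose Wittig reaction with commercial 3-(trimethylsilyl)prop-2-ynal should give (3E)-7-methyl-1-(trimethylsilyl)oct-3-en-1-yn-5-one F1. Cycloaddition of F1 with 2 under the conditions of step 5 should give the alkynyl cyclohexene 1-[(1S,2S,6R)-2-{[tert-butyl(dimethyl)silyl]oxy}-3-methyl-6-[(trimethylsilyl)ethynyl]cyclohex-3-en-1-yl]-3-methylbutan-1-one F2. Epoxidation as in step 6 should give the epoxy ketone F3 and Baeyer–Villiger oxidation as in step 7 the epoxy ester F4. Buffered TBAF/AcOH at −20 °C should remove the C-silyl group to give the terminal alkyne F5. A nickel-catalysed aldehyde–alkyne reductive coupling of F5 with 15 (Ni(cod)2, zerovalent nickel, the bulky carbene ligand 1,3-bis(2,6-diisopropylphenyl)imidazolidin-2-ylidene, Et3SiH, THF), in which the large ligand places the new C–C bond at the internal alkyne carbon, should give the triethylsilyl ether F6. HF·pyridine then removes both silyl groups and the route is rejoined at 17.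

2. Step 7. The isobutyl CH2 may migrate in competition with C1, which carries two electron-withdrawing β-substituents; peracid addition to the hindered carbonyl may be slow; or the bromoalkene may be oxidised. Fallback: a methyl ketone is used, for which migration of the ring carbon is unambiguous, and the acyl group is exchanged afterwards. The fallback sets out from 5, whose Wittig reaction with commercial 1-(triphenyl-λ5-phosphanylidene)propan-2-one should give (3E)-5-bromohexa-3,5-dien-2-one F7. Cycloaddition with 2, using the oxazaborolidinium enantiomer found in a screen to favour the (1S,2S,6R) adduct and otherwise run as in step 5, should give the methyl ketone F8, epoxidation as in step 6 the epoxy ketone F9, and Baeyer–Villiger oxidation the acetate F10. Reductive cleavage of the acetate with i-Bu2AlH at −78 °C should give the alcohol F11, and acylation with 7 (pyridine, cat. DMAP) rejoins the route at 13.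

3. Step 12. The acid may move the C10=C11 double bond into conjugation or hydrate the side-chain alkenes before the deactivated epoxy ketone opens; attack at the wrong epoxide carbon is the lesser concern. Fallback: the epoxide is hydrolysed before the side chain is attached, when only acid-stable groups are present, and the side chain is then built on the free diol. The fallback sets out from 13: HF·pyridine should give the alcohol F12, periodinane oxidation the epoxy ketone F13, and aqueous HClO4 (now under more forcing conditions if needed) the dihydroxy ketone F14. Nozaki–Hiyama–Kishi coupling of F14 with 15, which tolerates free hydroxyl and ketone groups, should give the triol F15, and MnO2 should oxidise only the allylic alcohol, rejoining the route at 19.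

**Further compounds**

F1 | step 5 | (3E)-7-methyl-1-(trimethylsilyl)oct-3-en-1-yn-5-one | CC(C)CC(=O)/C=C/C#C[Si](C)(C)C
F2 | step 5 | 1-[(1S,2S,6R)-2-{[tert-butyl(dimethyl)silyl]oxy}-3-methyl-6-[(trimethylsilyl)ethynyl]cyclohex-3-en-1-yl]-3-methylbutan-1-one | C[Si](C)(C)C#C[C@@H]1CC=C(C)[C@@H](O[Si](C)(C)C(C)(C)C)[C@H]1C(=O)CC(C)C
F3 | step 5 | 1-[(1S,2S,3S,4R,6S)-2-{[tert-butyl(dimethyl)silyl]oxy}-1-methyl-4-[(trimethylsilyl)ethynyl]-7-oxabicyclo[4.1.0]heptan-3-yl]-3-methylbutan-1-one | C[Si](C)(C)C#C[C@@H]1C[C@@H]2O[C@]2(C)[C@@H](O[Si](C)(C)C(C)(C)C)[C@H]1C(=O)CC(C)C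
F4 | step 5 | (1S,2S,3S,4S,6S)-2-{[tert-butyl(dimethyl)silyl]oxy}-1-methyl-4-[(trimethylsilyl)ethynyl]-7-oxabicyclo[4.1.0]heptan-3-yl 3-methylbutanoate | C[Si](C)(C)C#C[C@@H]1C[C@@H]2O[C@]2(C)[C@@H](O[Si](C)(C)C(C)(C)C)[C@H]1OC(=O)CC(C)C
F5 | step 5 | (1S,2S,3S,4S,6S)-2-{[tert-butyl(dimethyl)silyl]oxy}-4-ethynyl-1-methyl-7-oxabicyclo[4.1.0]heptan-3-yl 3-methylbutanoate | C#C[C@@H]1C[C@@H]2O[C@]2(C)[C@@H](O[Si](C)(C)C(C)(C)C)[C@H]1OC(=O)CC(C)C
F6 | step 5 | (1S,2S,3S,4S,6S)-2-{[tert-butyl(dimethyl)silyl]oxy}-1-methyl-4-{6-methyl-3-[(triethylsilyl)oxy]hepta-1,5-dien-2-yl}-7-oxabicyclo[4.1.0]heptan-3-yl 3-methylbutanoate (both silyloxy epimers) | C=C(C(CC=C(C)C)O[Si](CC)(CC)CC)[C@@H]1C[C@@H]2O[C@]2(C)[C@@H](O[Si](C)(C)C(C)(C)C)[C@H]1OC(=O)CC(C)C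
F7 | step 7 | (3E)-5-bromohexa-3,5-dien-2-one | CC(=O)/C=C/C(Br)=C
F8 | step 7 | 1-[(1S,2S,6R)-6-(1-bromoethenyl)-2-{[tert-butyl(dimethyl)silyl]oxy}-3-methylcyclohex-3-en-1-yl]ethan-1-one | C=C(Br)[C@@H]1CC=C(C)[C@@H](O[Si](C)(C)C(C)(C)C)[C@H]1C(C)=O
F9 | step 7 | 1-[(1S,2S,3S,4R,6S)-4-(1-bromoethenyl)-2-{[tert-butyl(dimethyl)silyl]oxy}-1-methyl-7-oxabicyclo[4.1.0]heptan-3-yl]ethan-1-one | C=C(Br)[C@@H]1C[C@@H]2O[C@]2(C)[C@@H](O[Si](C)(C)C(C)(C)C)[C@H]1C(C)=O
F10 | step 7 | (1S,2S,3S,4R,6S)-4-(1-bromoethenyl)-2-{[tert-butyl(dimethyl)silyl]oxy}-1-methyl-7-oxabicyclo[4.1.0]heptan-3-yl acetate | C=C(Br)[C@@H]1C[C@@H]2O[C@]2(C)[C@@H](O[Si](C)(C)C(C)(C)C)[C@H]1OC(C)=O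
F11 | step 7 | (1S,2S,3S,4R,6S)-4-(1-bromoethenyl)-2-{[tert-butyl(dimethyl)silyl]oxy}-1-methyl-7-oxabicyclo[4.1.0]heptan-3-ol | C=C(Br)[C@@H]1C[C@@H]2O[C@]2(C)[C@@H](O[Si](C)(C)C(C)(C)C)[C@H]1O
F12 | step 12 | (1R,2S,3S,4R,6S)-4-(1-bromoethenyl)-2-hydroxy-1-methyl-7-oxabicyclo[4.1.0]heptan-3-yl 3-methylbutanoate | C=C(Br)[C@@H]1C[C@@H]2O[C@]2(C)[C@@H](O)[C@H]1OC(=O)CC(C)C
F13 | step 12 | (1S,3S,4R,6S)-4-(1-bromoethenyl)-1-methyl-2-oxo-7-oxabicyclo[4.1.0]heptan-3-yl 3-methylbutanoate | C=C(Br)[C@@H]1C[C@@H]2O[C@]2(C)C(=O)[C@H]1OC(=O)CC(C)C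
F14 | step 12 | (1S,3S,4R,6R)-6-(1-bromoethenyl)-3,4-dihydroxy-3-methyl-2-oxocyclohexyl 3-methylbutanoate | C=C(Br)[C@@H]1C[C@@H](O)[C@](C)(O)C(=O)[C@H]1OC(=O)CC(C)C
F15 | step 12 | (1S,3S,4R,6S)-3,4-dihydroxy-6-(3-hydroxy-6-methylhepta-1,5-dien-2-yl)-3-methyl-2-oxocyclohexyl 3-methylbutanoate (both carbinol epimers) | C=C(C(O)CC=C(C)C)[C@@H]1C[C@@H](O)[C@](C)(O)C(=O)[C@H]1OC(=O)CC(C)C
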